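(All constants are invented; the flask was simulated.)

A small charge of electrophile, 0.050 M, meets 1.50 equiv of nucleophile in this flask, and I want to know how far it gets.

electrophile 0.050 M; nucleophile 1.50 equiv; buffer base 2.00 equiv; buffer acid 0.300 equiv; protic impurity 0.0100 M; time 80 s

- part of the electrophile that has reacted at 80 s
- pH of the solution at 80 s

The main step alone, with rate constant 0.313 M⁻¹ s⁻¹ and the nucleophile held as charged (pseudo-first-order), gives a half-life of 30 s and 84.7 % reacted by 80 s.

Now I add the protons. Each turnover releases one acid, and it lands on nucleophile rather than buffer base because the nucleophile's constant 1.0 × 10⁻⁹ M lies far below the buffer's 1.6 × 10⁻⁵ M. So each electrophile costs two nucleophiles, and the charge reaches to 75.0 % conversion.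

Then the rest. The buffer acid, 0.300 equiv, hands its protons to nucleophile at the start, and the protic impurity, 0.0100 M, eats one nucleophile each with the larger constant 1.37 M⁻¹ s⁻¹. That leaves spare nucleophile of 0.0500 M. Divided by two and by the electrophile charged, this gives 50.0 %, the budget line: the conversion at which the spare nucleophile has been used. Nucleophile is thus the limiting reagent.

I take the impurity as used from the outset, so spare nucleophile is two for each electrophile still short of the line. The gap then closes on a clock of 63.9 s. Call g the line times the exponential of minus time over clock, here 0.143. The unreacted share is what lies beyond the line divided by one minus g, which gives 41.7 % reacted. That leaves 0.00834 M nucleophile against 0.0358 M protonated, so the pH is 8.37.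

The forecast says 43 % and pH 8.34, a higher conversion than mine. It follows the protic impurity down along the way, where I took it as used from the outset, but its count is the same as mine: “Each electrophile consumed removes two free nucleophiles”.

The flask gives 43.0 % reacted and pH 8.34.

    electrophile + nucleophile → acid + product + leaving group (k1 = 0.313 M⁻¹ s⁻¹)
    protonated nucleophile ⇌ nucleophile + acid, settled at all times (K2 = 1.0 × 10⁻⁹ M)
    buffer acid ⇌ buffer base + acid, settled at all times (K3 = 1.6 × 10⁻⁵ M)
    nucleophile + protic impurity → quenched reagent (k4 = 1.37 M⁻¹ s⁻¹)

In this flask 10.6 % of the charged nucleophile is still free at 80.0 s. At 240 s the conversion reads 50.2 %, level with the line, and at 800 s it reads 52.3 %, beyond it. With 3.80 equiv of nucleophile, the neighbour flask has its line at 165 %, beyond the whole charge, and it reads 91.3 % reacted at 80 s, with 38.8 % of its nucleophile still free.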